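**Retrosynthetic overview**
- Feature: ring A (dibromo ring: C1 hydroxyl, C2 and C4 bromine, C6 ether oxygen) and ring B (tribromo ring: C1' ether oxygen, C3', C4', C5' bromine, C6' hydroxyl) carry their hydroxyl carbons C1 and C6' ortho to the bridging oxygen, so both hydroxyls can be carried as formyl groups.
- Target 13 ⇐ bis-formate 10 (methanolysis) ⇐ dialdehyde 7 by a twofold Baeyer–Villiger oxidation that makes the C1–O and C6'–O bonds.
- Dialdehyde 7 ⇐ salicylaldehyde 4 + 2,4-dibromo-6-fluorobenzaldehyde 5 by SNAr at C6 of ring A; the ring-A formyl group that later becomes the C1 hydroxyl activates the fluoride.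
- Salicylaldehyde 4 ⇐ 3,4,5-tribromophenol 1 by ortho-formylation (the two ortho positions are equivalent).
- No ring is formed; both benzene rings and all five bromines come with the two building blocks.

Key step: step 3

Remark: the target has no stereocentre and is achiral, so no enantiomer has to be controlled; 1 and 5 are taken to be commercially available.

**Step 1**
Reactants: 1 3,4,5-tribromophenol
Product: 4 2,3,4-tribromo-6-hydroxybenzaldehyde, via magnesium phenoxide 2 (not isolated), via hydroxymethylphenol 3 (not isolated)
Conditions: anhydrous MgCl2 (2 equiv), Et3N (3 equiv), (CH2O)n (6 equiv), MeCN, reflux; then 1 M HCl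
Reagents that add atoms: paraformaldehyde (as formaldehyde), C=O
Why: Magnesium-mediated ortho-formylation of a phenol (Casnati–Skattebøl type), in which the magnesium phenoxide delivers formaldehyde to the only free ring positions (C2/C6, equivalent) and the resulting hydroxymethyl magnesium salt is oxidised by a second formaldehyde through hydride transfer; halophenols are established substrates and the deactivated product should not be formylated again.

**Step 2**
Reactants: 4 2,3,4-tribromo-6-hydroxybenzaldehyde; 5 2,4-dibromo-6-fluorobenzaldehyde (1.1 equiv)
Product: 7 2,3,4-tribromo-6-(3,5-dibromo-2-formylphenoxy)benzaldehyde, via potassium phenoxide 6 (not isolated)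
Conditions: K2CO3 (1.5 equiv), dry DMF, 90 °C, N2
Reagents that add atoms: none
Why: Nucleophilic aromatic substitution of a fluoride ortho to a formyl group by a phenoxide, the known way to bis(2-formylaryl) ethers from salicylaldehydes and 2-fluorobenzaldehydes; fluoride should leave far faster than the bromines ortho and para to the formyl groups, the two meta bromines add inductive activation, and neither aldehyde has an enolisable hydrogen.

**Step 3**
Reactants: 7 2,3,4-tribromo-6-(3,5-dibromo-2-formylphenoxy)benzaldehyde
Product: 10 2,3,4-tribromo-6-[3,5-dibromo-2-(formyloxy)phenoxy]phenyl formate, via ring-A formate aldehyde 8 (not isolated), via ring-B formate aldehyde 9 (not isolated)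
Conditions: mCPBA (5 equiv, dried in CH2Cl2), TFA (0.2 equiv), CH2Cl2, 0 °C to reflux; cold aq. Na2SO3, brief cold NaHCO3 wash; crude 10 taken on
Reagents that add atoms: mCPBA (3-chloroperbenzoic acid), OOC(=O)c1cccc(Cl)c1
Why: Each formyl carbonyl adds the peracid to give a Criegee adduct, and the ring carbon then shifts from carbon to the proximal peroxide oxygen as 3-chlorobenzoate leaves, which makes the C1–O bond on the dibromo ring and the C6'–O bond on the tribromo ring and leaves each former carbonyl carbon as a formate. This is the Baeyer–Villiger (Dakin-type) oxidation of ortho-aryloxy- and ortho-alkoxybenzaldehydes to aryl formates, a known reaction of brominated diaryl ether aldehydes. No ring is closed and no stereocentre is created. The selectivity needed is aryl over hydride migration on two electron-poor rings: on each ring the ether oxygen ortho to the migrating carbon donates a lone pair into the electron-deficient migrating centre, and the acidic, non-basic medium keeps the adduct protonated, the state from which aryl migration is preferred. The less electron-poor dibromo ring should react first (8), but either monoformate (8 or 9) is carried on to 10 by the excess peracid. The aryl bromides, the diaryl ether and the formates are inert to the peracid, and any formate lost in the wash does not matter because step 4 removes both.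

**Step 4**
Reactants: 10 2,3,4-tribromo-6-[3,5-dibromo-2-(formyloxy)phenoxy]phenyl formate
Product: 13 2,3,4-tribromo-6-(3,5-dibromo-2-hydroxyphenoxy)phenol, via ring-B formate phenol 11 (not isolated), via ring-A formate phenol 12 (not isolated)
Conditions: HCl (cat., methanolic), MeOH–THF, rt
Reagents that add atoms: none
Why: Acid-catalysed transesterification (methanolysis) of two aryl formates, the most labile aryl esters, should release both phenols in either order through 11 or 12, while the acidic medium avoids phenoxide chemistry on the polybrominated rings and leaves the ether and the bromines untouched.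

**Compound list**
1 | 3,4,5-tribromophenol | Oc1cc(Br)c(Br)c(Br)c1 | starting material
2 | chloromagnesium 3,4,5-tribromophenoxide | Cl[Mg]Oc1cc(Br)c(Br)c(Br)c1 | intermediate
3 | 3,4,5-tribromo-2-(hydroxymethyl)phenol (held in the flask as its magnesium salt) | OCc1c(O)cc(Br)c(Br)c1Br | intermediate
4 | 2,3,4-tribromo-6-hydroxybenzaldehyde | O=Cc1c(O)cc(Br)c(Br)c1Br | intermediate
5 | 2,4-dibromo-6-fluorobenzaldehyde | O=Cc1c(F)cc(Br)cc1Br | starting material
6 | potassium 3,4,5-tribromo-2-formylphenolate | [K+].[O-]c1cc(Br)c(Br)c(Br)c1C=O | intermediate
7 | 2,3,4-tribromo-6-(3,5-dibromo-2-formylphenoxy)benzaldehyde | O=Cc1c(Br)cc(Br)cc1Oc1cc(Br)c(Br)c(Br)c1C=O | intermediate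
8 | 2,4-dibromo-6-(3,4,5-tribromo-2-formylphenoxy)phenyl formate | O=COc1c(Br)cc(Br)cc1Oc1cc(Br)c(Br)c(Br)c1C=O | intermediate
9 | 2,3,4-tribromo-6-(3,5-dibromo-2-formylphenoxy)phenyl formate | O=Cc1c(Br)cc(Br)cc1Oc1cc(Br)c(Br)c(Br)c1OC=O | intermediate
10 | 2,3,4-tribromo-6-[3,5-dibromo-2-(formyloxy)phenoxy]phenyl formate | O=COc1c(Br)cc(Br)cc1Oc1cc(Br)c(Br)c(Br)c1OC=O | intermediate
11 | 2,3,4-tribromo-6-(3,5-dibromo-2-hydroxyphenoxy)phenyl formate | Oc1c(Br)cc(Br)cc1Oc1cc(Br)c(Br)c(Br)c1OC=O | intermediate
12 | 2,4-dibromo-6-(3,4,5-tribromo-2-hydroxyphenoxy)phenyl formate | O=COc1c(Br)cc(Br)cc1Oc1cc(Br)c(Br)c(Br)c1O | intermediate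
13 | 2,3,4-tribromo-6-(3,5-dibromo-2-hydroxyphenoxy)phenol | Oc1c(Br)cc(Br)cc1Oc1cc(Br)c(Br)c(Br)c1O | target

**Step count and risks**
Total steps: 4. Longest linear sequence: 4 steps (1 → 4 → 7 → 10 → 13); 5 enters at step 2.

Step 3 (highest risk): hydride migration may compete with aryl migration on one or both electron-poor rings and lead to carboxylic acids, or the oxidation of the tribromo ring may stall. Fallback: from dialdehyde 7, MeMgBr (THF, −78 °C) should add to both formyl groups without touching the aryl bromides and give the bis(1-hydroxyethyl) diaryl ether F1 as a diastereomer mixture. Dess–Martin oxidation should then give the diacetyl diaryl ether F2. Baeyer–Villiger oxidation of F2 with trifluoroperacetic acid (TFAA, urea–H2O2, Na2HPO4, CH2Cl2), where aryl competes only against the poorly migrating methyl group, should give the diacetate F3. Methanolysis of F3 (HCl, MeOH) comes back to the route at target 13.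

Step 2: the phenoxide of 4 is electron-poor and tied to its ortho carbonyl, so fluoride displacement may be slow, and displacement of activated bromines may then lead to oligomers. Fallback: from salicylaldehyde 4, NaBH4 (MeOH, 0 °C) should give the hydroxymethylphenol 3, here isolated as the free phenol. Its phenoxide is more nucleophilic, and with K2CO3 in DMF it should displace the fluoride of 5 to give 2,4-dibromo-6-[3,4,5-tribromo-2-(hydroxymethyl)phenoxy]benzaldehyde F4. MnO2 in CH2Cl2 should oxidise the benzylic alcohol of F4 and rejoin the route at dialdehyde 7.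

Step 1: formylation at an ortho position flanked by bromine on an electron-poor phenoxide may be sluggish, stop at the hydroxymethyl stage or drift into diarylmethane condensation. Fallback: from phenol 1, a Duff formylation (hexamethylenetetramine, TFA, reflux; then aq. HCl), which uses an iminium electrophile under acid and tolerates deactivated phenols, should lead directly to salicylaldehyde 4 with no new isolated compound.

**Further compounds**
F1 | step 3 | 1-[2,3,4-tribromo-6-[3,5-dibromo-2-(1-hydroxyethyl)phenoxy]phenyl]ethan-1-ol (diastereomer mixture) | CC(O)c1c(Br)cc(Br)cc1Oc1cc(Br)c(Br)c(Br)c1C(C)O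
F2 | step 3 | 1-[6-(2-acetyl-3,5-dibromophenoxy)-2,3,4-tribromophenyl]ethan-1-one | CC(=O)c1c(Br)cc(Br)cc1Oc1cc(Br)c(Br)c(Br)c1C(C)=O
F3 | step 3 | 6-(2-acetoxy-3,5-dibromophenoxy)-2,3,4-tribromophenyl acetate | CC(=O)Oc1c(Br)cc(Br)cc1Oc1cc(Br)c(Br)c(Br)c1OC(C)=O
F4 | step 2 | 2,4-dibromo-6-[3,4,5-tribromo-2-(hydroxymethyl)phenoxy]benzaldehyde | O=Cc1c(Br)cc(Br)cc1Oc1cc(Br)c(Br)c(Br)c1CO
F0 | step 1 | none | none
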